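**Assumption:** the target has no stereocentres (it is achiral), so there is no enantiomer to control; the transient sp3 centres in the ring-forming steps are made racemic and erased on aromatisation.

## Retrosynthetic overview

1. Target 22 ← one-pot hydrogenolysis of the doubly benzyl-protected depside 21 (benzyl ester on ring B, benzyl ether on ring A).
2. 21 ← aryl ester (depside) bond formed between A-ring acid 19 and B-ring phenol 11.
3. 19 and 11 ← O-differentiation of two resorcylates (16 and 6), using the chelated 2-OH versus the free 4-OH.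
4. Each resorcylate ← aromatisation of a cyclohexane-1,3-dione ester ← intermolecular Michael addition of dimethyl malonate to an enone, with in-situ Claisen (Dieckmann) ring closure.
5. Ring order: ring B (pentyl, steps 1–2) first, ring A (propyl, steps 8–9) second; the union forms no ring.

## Route

**Step 1**
Reactants: 1 dimethyl malonate; 2 (E)-non-3-en-2-one
Product: 4 methyl 2-hydroxy-4-oxo-6-pentylcyclohex-2-ene-1-carboxylate (racemic; enol form of the 2,4-dione), via Michael adduct 3 (not isolated)
Conditions: NaOMe (1.1 equiv), MeOH, reflux, 4 h; then aq. HCl, 0 °C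
Reagents that add atoms: none
Why: Intermolecular Michael addition of the malonate anion to the enone, then intramolecular Claisen (Dieckmann) condensation of the methyl-ketone enolate onto one ester, driven by the stabilised dione enolate; the two transient stereocentres are racemic and disappear in step 2.

**Step 2**
Reactants: 4 methyl 2-hydroxy-4-oxo-6-pentylcyclohex-2-ene-1-carboxylate
Product: 6 methyl 2,4-dihydroxy-6-pentylbenzoate (methyl olivetolate), via bromo-dione 5 (not isolated)
Conditions: Br2 (1.0 equiv), DMF, 0 °C, then 80 °C, 12 h; aq. Na2S2O3 wash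
Reagents that add atoms: none
Why: Halogenation–dehydrobromination aromatisation: α-bromination of the 1,3-dione, thermal loss of HBr and tautomerisation give the resorcylate; the methyl ester survives if the bath stays at or below 80 °C.

**Step 3**
Reactants: 6 methyl 2,4-dihydroxy-6-pentylbenzoate
Product: 7 methyl 4-(allyloxy)-2-hydroxy-6-pentylbenzoate
Conditions: allyl bromide (1.05 equiv), K2CO3 (1.1 equiv), acetone, rt to 40 °C
Reagents that add atoms: allyl bromide, C=CCBr
Why: Regioselective Williamson etherification; the 4-OH is more acidic and unchelated, while the 2-OH is hydrogen-bonded to the ester carbonyl and stays free.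

**Step 4**
Reactants: 7 methyl 4-(allyloxy)-2-hydroxy-6-pentylbenzoate
Product: 8 methyl 4-(allyloxy)-2-methoxy-6-pentylbenzoate
Conditions: MeI (3 equiv), K2CO3 (2 equiv), DMF, 50 °C
Reagents that add atoms: iodomethane, CI
Why: Williamson O-methylation of the remaining chelated phenol under more forcing conditions (excess MeI, dipolar aprotic solvent); 50 °C is far below aromatic Claisen rearrangement temperatures.

**Step 5**
Reactants: 8 methyl 4-(allyloxy)-2-methoxy-6-pentylbenzoate
Product: 9 4-(allyloxy)-2-methoxy-6-pentylbenzoic acid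
Conditions: KOH (10 equiv), EtOH/H2O (2:1), reflux, 24–48 h; then 1 M HCl, 0 °C, to pH 3
Reagents that add atoms: potassium hydroxide (aqueous), [K+].[OH-]
Why: Saponification of a di-ortho-substituted benzoate with excess hydroxide at reflux; aryl allyl and methyl ethers are inert to aqueous alcoholic base, and cold acidification avoids protodecarboxylation.

**Step 6**
Reactants: 9 4-(allyloxy)-2-methoxy-6-pentylbenzoic acid
Product: 10 benzyl 4-(allyloxy)-2-methoxy-6-pentylbenzoate
Conditions: BnBr (1.1 equiv), K2CO3 (1.5 equiv), DMF, rt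
Reagents that add atoms: benzyl bromide, BrCc1ccccc1
Why: SN2 O-alkylation of the carboxylate, which is insensitive to the steric hindrance around the carbonyl carbon.

**Step 7**
Reactants: 10 benzyl 4-(allyloxy)-2-methoxy-6-pentylbenzoate
Product: 11 benzyl 4-hydroxy-2-methoxy-6-pentylbenzoate
Conditions: Pd(PPh3)4 (3 mol %), morpholine (3 equiv), THF, rt
Reagents that add atoms: none
Why: Tsuji–Trost deallylation: Pd(0) ionises the aryl allyl ether to a π-allyl complex that morpholine captures, freeing the phenol without touching the benzyl ester or methyl ether.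

**Step 8**
Reactants: 1 dimethyl malonate; 12 (E)-hept-3-en-2-one
Product: 14 methyl 2-hydroxy-4-oxo-6-propylcyclohex-2-ene-1-carboxylate (racemic; enol form of the 2,4-dione), via Michael adduct 13 (not isolated)
Conditions: NaOMe (1.1 equiv), MeOH, reflux, 4 h; then aq. HCl, 0 °C
Reagents that add atoms: none
Why: Same intermolecular Michael addition / intramolecular Claisen (Dieckmann) annulation as step 1; the stereocentres are racemic and erased in step 9.

**Step 9**
Reactants: 14 methyl 2-hydroxy-4-oxo-6-propylcyclohex-2-ene-1-carboxylate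
Product: 16 methyl 2,4-dihydroxy-6-propylbenzoate (methyl divarinate), via bromo-dione 15 (not isolated)
Conditions: Br2 (1.0 equiv), DMF, 0 °C, then 80 °C, 12 h; aq. Na2S2O3 wash
Reagents that add atoms: none
Why: Bromination–dehydrobromination aromatisation of the 1,3-dione, exactly as in step 2.

**Step 10**
Reactants: 16 methyl 2,4-dihydroxy-6-propylbenzoate
Product: 17 methyl 2-hydroxy-4-methoxy-6-propylbenzoate
Conditions: MeI (1.1 equiv), K2CO3 (1.1 equiv), acetone, rt to 40 °C
Reagents that add atoms: iodomethane, CI
Why: Regioselective Williamson methylation of the free, more acidic 4-OH; the chelated 2-OH is left untouched with one equivalent of reagent.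

**Step 11**
Reactants: 17 methyl 2-hydroxy-4-methoxy-6-propylbenzoate
Product: 18 methyl 2-(benzyloxy)-4-methoxy-6-propylbenzoate
Conditions: BnBr (1.5 equiv), K2CO3 (2 equiv), DMF, 70 °C
Reagents that add atoms: benzyl bromide, BrCc1ccccc1
Why: Williamson benzylation of the hydrogen-bonded ortho phenol under forcing conditions, masking it for the later acylation.

**Step 12**
Reactants: 18 methyl 2-(benzyloxy)-4-methoxy-6-propylbenzoate
Product: 19 2-(benzyloxy)-4-methoxy-6-propylbenzoic acid
Conditions: KOH (10 equiv), DMSO/H2O (4:1), 100 °C; then 1 M HCl, 0 °C, to pH 3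
Reagents that add atoms: potassium hydroxide (aqueous), [K+].[OH-]
Why: Saponification of the hindered ester with poorly solvated hydroxide in aqueous DMSO; benzyl and methyl aryl ethers are stable to base.

**Step 13**
Reactants: 19 2-(benzyloxy)-4-methoxy-6-propylbenzoic acid; 11 benzyl 4-hydroxy-2-methoxy-6-pentylbenzoate
Product: 21 benzyl 4-{[2-(benzyloxy)-4-methoxy-6-propylbenzoyl]oxy}-2-methoxy-6-pentylbenzoate, via mixed trifluoroacetic anhydride 20 (not isolated)
Conditions: TFAA (3 equiv), toluene, rt, 4–16 h
Reagents that add atoms: none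
Why: Mixed-anhydride esterification (TFAA method): the electron-rich, di-ortho-substituted acid forms an acyl trifluoroacetate/acylium species that acylates the unhindered 4-OH of 11 under base-free conditions.

**Step 14**
Reactants: 21 benzyl 4-{[2-(benzyloxy)-4-methoxy-6-propylbenzoyl]oxy}-2-methoxy-6-pentylbenzoate
Product: 22 4-[(2-hydroxy-4-methoxy-6-propylbenzoyl)oxy]-2-methoxy-6-pentylbenzoic acid (target)
Conditions: H2 (1 atm), 10 % Pd/C, EtOAc, rt
Reagents that add atoms: none
Why: Catalytic hydrogenolysis cleaves the benzyl ester and the benzyl ether together under neutral conditions that leave the depside ester intact; no stereocentre is involved.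

## Compound list

1 | dimethyl malonate | COC(=O)CC(=O)OC | starting material
2 | (E)-non-3-en-2-one | CCCCC/C=C/C(C)=O | starting material
3 | dimethyl 2-(2-oxononan-4-yl)propanedioate (racemic Michael adduct) | CCCCCC(CC(C)=O)C(C(=O)OC)C(=O)OC | intermediate (not isolated)
4 | methyl 2-hydroxy-4-oxo-6-pentylcyclohex-2-ene-1-carboxylate (racemic, cis/trans mixture, enol tautomer) | CCCCCC1CC(=O)C=C(O)C1C(=O)OC | intermediate
5 | methyl 3-bromo-2,4-dioxo-6-pentylcyclohexane-1-carboxylate (bromo-dione, stereoisomer mixture) | CCCCCC1CC(=O)C(Br)C(=O)C1C(=O)OC | intermediate (not isolated)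
6 | methyl 2,4-dihydroxy-6-pentylbenzoate | CCCCCc1cc(O)cc(O)c1C(=O)OC | intermediate
7 | methyl 4-(allyloxy)-2-hydroxy-6-pentylbenzoate | CCCCCc1cc(OCC=C)cc(O)c1C(=O)OC | intermediate
8 | methyl 4-(allyloxy)-2-methoxy-6-pentylbenzoate | CCCCCc1cc(OCC=C)cc(OC)c1C(=O)OC | intermediate
9 | 4-(allyloxy)-2-methoxy-6-pentylbenzoic acid | CCCCCc1cc(OCC=C)cc(OC)c1C(=O)O | intermediate
10 | benzyl 4-(allyloxy)-2-methoxy-6-pentylbenzoate | CCCCCc1cc(OCC=C)cc(OC)c1C(=O)OCc1ccccc1 | intermediate
11 | benzyl 4-hydroxy-2-methoxy-6-pentylbenzoate | CCCCCc1cc(O)cc(OC)c1C(=O)OCc1ccccc1 | intermediate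
12 | (E)-hept-3-en-2-one | CCC/C=C/C(C)=O | starting material
13 | dimethyl 2-(2-oxoheptan-4-yl)propanedioate (racemic Michael adduct) | CCCC(CC(C)=O)C(C(=O)OC)C(=O)OC | intermediate (not isolated)
14 | methyl 2-hydroxy-4-oxo-6-propylcyclohex-2-ene-1-carboxylate (racemic, cis/trans mixture, enol tautomer) | CCCC1CC(=O)C=C(O)C1C(=O)OC | intermediate
15 | methyl 3-bromo-2,4-dioxo-6-propylcyclohexane-1-carboxylate (bromo-dione, stereoisomer mixture) | CCCC1CC(=O)C(Br)C(=O)C1C(=O)OC | intermediate (not isolated)
16 | methyl 2,4-dihydroxy-6-propylbenzoate | CCCc1cc(O)cc(O)c1C(=O)OC | intermediate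
17 | methyl 2-hydroxy-4-methoxy-6-propylbenzoate | CCCc1cc(OC)cc(O)c1C(=O)OC | intermediate
18 | methyl 2-(benzyloxy)-4-methoxy-6-propylbenzoate | CCCc1cc(OC)cc(OCc2ccccc2)c1C(=O)OC | intermediate
19 | 2-(benzyloxy)-4-methoxy-6-propylbenzoic acid | CCCc1cc(OC)cc(OCc2ccccc2)c1C(=O)O | intermediate
20 | 2-(benzyloxy)-4-methoxy-6-propylbenzoic trifluoroacetic anhydride | CCCc1cc(OC)cc(OCc2ccccc2)c1C(=O)OC(=O)C(F)(F)F | intermediate (not isolated)
21 | benzyl 4-{[2-(benzyloxy)-4-methoxy-6-propylbenzoyl]oxy}-2-methoxy-6-pentylbenzoate | CCCCCc1cc(OC(=O)c2c(OCc3ccccc3)cc(OC)cc2CCC)cc(OC)c1C(=O)OCc1ccccc1 | intermediate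
22 | 4-[(2-hydroxy-4-methoxy-6-propylbenzoyl)oxy]-2-methoxy-6-pentylbenzoic acid | CCCCCc1cc(OC(=O)c2c(O)cc(OC)cc2CCC)cc(OC)c1C(=O)O | target

## Totals

Total step count: 14.
Longest linear sequence: 9 steps (steps 1–7, then 13 and 14); the A-ring branch is 5 steps (8–12) before the union.

## Steps most likely to fail, with fallbacks

**Step 2 (aromatisation with one equivalent of Br2).** The risks are over-bromination of the electron-rich ring and loss of the ester group if the mixture is overheated. The fallback embraces over-bromination and sets out from 4. Treatment with excess Br2 (3 equiv) in acetic acid at rt aromatises and brominates both free ring positions, giving methyl 3,5-dibromo-2,4-dihydroxy-6-pentylbenzoate F1 as a single crystalline product. Hydrogenolytic debromination (H2, Pd/C, NaOAc, MeOH, rt) then removes both bromines, and the route is rejoined at 6.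

**Step 5 (hydrolysis of the di-ortho-substituted methyl ester bearing an allyl ether).** The risks are very slow acyl substitution or allyl-to-propenyl isomerisation under harsher base. The fallback replaces acyl substitution by a redox detour and sets out from 8. LiAlH4 in THF reduces the hindered ester to [4-(allyloxy)-2-methoxy-6-pentylphenyl]methanol F2. MnO2 in CH2Cl2 oxidises this to 4-(allyloxy)-2-methoxy-6-pentylbenzaldehyde F3. Pinnick oxidation (NaClO2, NaH2PO4, 2-methyl-2-butene, t-BuOH/H2O) then gives the acid, and the route is rejoined at 9.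

**Step 13 (esterification of a hindered acid with an electron-poor phenol).** The risks are incomplete acylation or partial loss of a benzyl group in the acidic medium. The fallback switches to a base-mediated acylation with an isolated acyl chloride and sets out from 19. Oxalyl chloride with catalytic DMF in CH2Cl2 gives 2-(benzyloxy)-4-methoxy-6-propylbenzoyl chloride F4. This is added to the sodium phenoxide of 11 (NaH, THF, 0 °C to rt), and the route is rejoined at 21.

## Further compounds

F1 | step 2 | methyl 3,5-dibromo-2,4-dihydroxy-6-pentylbenzoate | CCCCCc1c(Br)c(O)c(Br)c(O)c1C(=O)OC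
F2 | step 5 | [4-(allyloxy)-2-methoxy-6-pentylphenyl]methanol | CCCCCc1cc(OCC=C)cc(OC)c1CO
F3 | step 5 | 4-(allyloxy)-2-methoxy-6-pentylbenzaldehyde | CCCCCc1cc(OCC=C)cc(OC)c1C=O
F4 | step 13 | 2-(benzyloxy)-4-methoxy-6-propylbenzoyl chloride | CCCc1cc(OC)cc(OCc2ccccc2)c1C(Cl)=O
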